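1. The vessel is closed, stirred and held at 90 °C. It is the south flask, followed so far, and the earlier south-east run stands beside it.

the same everywhere: substrate 0.10 M

|  | reagent | capture agent | free catalyst | temperature | remark | time |
|---|---|---|---|---|---|---|
| south | 0.11 M | 5 mM | 5 mM | 90 °C | the very flask that is asked about, followed so far |  |
| south-east | 0.11 M | 5 mM | 2.5 mM | 85 °C | run made earlier |  |
| flask | 0.110 M | 5.00 mM | 5.0 mM | 90 °C |  | 8.0 min |

south run (percent of the substrate charged)

| time / min | target / % |
|---|---|
| 0.333 | 3.0 |
| 1.00 | 11.0 |
| 2.00 | 16.4 |
| 3.00 | 20.3 |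
| 4.00 | 21.2 |
| 5.00 | 20.7 |
| 6.00 | 21.3 |

south-east run (percent of the substrate charged)

| time / s | target / % |
|---|---|
| 15.0 | 0.6 |
| 30.0 | 3.2 |
| 40.0 | 3.0 |
| 60.0 | 4.6 |
| 80.0 | 5.2 |
| 90.0 | 6.4 |

(standard deviation of a reading: 1 percentage point)

- target taken out counts as made
- the earlier runs were read with a standard deviation of 1 percentage point
- additions bring no volume worth counting

- winter: at 8.0 min take out 90% of the target then present, then wait 15 min
- noon: at 8.0 min add free catalyst, 100% of the amount charged, then wait 15 min
- summer: change nothing and wait 15 min more
- autumn: at 8.0 min raise the temperature by 15 K, then wait 15 min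
- spring: at 8.0 min add reagent, 50.0% of the amount charged, then wait 15 min

- target, in percent of the substrate first charged, at 8.0 min
- the remedy with the largest gain of target, or "none" below 2 percentage points (winter / noon / summer / autumn / spring / none)
- target present, with what was taken out counted in, in percent of the substrate first charged, after summer
- target present, with what was taken out counted in, in percent of the substrate first charged, after spring

2. What is in it: target read 21.2% at 4.00 min and 21.3% at 6.00 min, a step less than the scatter of 1 percentage point. From 4.00 min on, the south readings stay within that scatter.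

3. What we count: at 1.00 min the south flask read 2.39 times the south-east run, which has half the free catalyst and stands at 85 °C. Both settings differ at once, so these readings do not part them; we choose to count target per catalyst. The charged c(substrate) times the last south reading, over the charged c(free catalyst), gives 4.26; these are the rounds per catalyst, the turnover number.

4. What will stand there: our count gives 21.3% at 8.0 min in the south flask, and we expect the same after summer or spring, which bring no catalyst.

5. What not to touch: leave the temperature alone, for the runs so far stand at 90 °C and 85 °C. Noon is our choice, and doubling c(free catalyst) should add 21 points.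

6. The forecast agrees on the choice: 21.5% now (20.5% to 22.8%), noon best, 22% after summer, 22.5% after spring. In its words: “Fresh catalyst would find the capture agent used up and keep working”.

    reagent + free catalyst → catalyst intermediate A (k = 1.74 L mol⁻¹ s⁻¹, Ea = 53.0 kJ mol⁻¹)
    catalyst intermediate A → catalyst intermediate B (k = 0.204 s⁻¹, Ea = 78.0 kJ mol⁻¹)
    substrate + catalyst intermediate B ⇌ catalyst intermediate C (K = 10.9 L mol⁻¹, k = 167 L mol⁻¹ s⁻¹, Ea = 57.0 kJ mol⁻¹, ΔH = 0 kJ mol⁻¹)
    catalyst intermediate C → free catalyst + target (k = 0.284 s⁻¹, Ea = 80.0 kJ mol⁻¹)
    reagent + catalyst intermediate A → spent catalyst (k = 0.237 L mol⁻¹ s⁻¹, Ea = 54.0 kJ mol⁻¹)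
    catalyst intermediate C + capture agent → trapped intermediate (k = 2.33 L mol⁻¹ s⁻¹, Ea = 39.0 kJ mol⁻¹)
    target ⇌ isomer of the product (K = 2.36, k = 0.00182 s⁻¹, Ea = 99.0 kJ mol⁻¹, ΔH = 20.0 kJ mol⁻¹)
    (constants at 90 °C)

The flask gives 19.8% at 8.0 min, 11.9% after summer and 11.5% after spring, and noon is best, gaining 16 points. In the scheme target and isomer of the product pass into each other, so we count both: at 8.00 min the flask holds 19.8% target and 13.4% isomer of the product, which is 6.64 rounds per catalyst charged, more than our 4.26. For the neighbouring flask with 0.013 M of free catalyst, those rounds give 86.4%. At 8.00 min that neighbouring flask holds 52.5% target and 34.2% isomer of the product, together 86.7%, with 23.2% of its catalyst still free.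

The readings were generated by integration on assumed constants.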